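The ash run was charged with more incoming ligand than the alder run, and at 0.167 min it held more complex with one exchanged, 22% against 14%. The decision for the new flask is when to stop it.

| flask | starting complex | incoming ligand | leaving ligand | remark | time |
|---|---|---|---|---|---|
| alder | 0.28 M | 0.21 M | 0.28 M | run made earlier |  |
| ash | 0.28 M | 0.32 M | 0.28 M | run made earlier |  |
| flask | 0.28 M | 0.420 M | 0.280 M |  | 12 min |

- alder (time / min: complex with one exchanged / %, complex with three exchanged / %): 0.167: 14, 0; 0.417: 22, 1; 1.00: 30, 0; 2.50: 32, 10; 5.00: 33, 10; 12.0: 32, 5
- ash (time / min: complex with one exchanged / %, complex with three exchanged / %): 0.167: 22, 1; 0.417: 30, 2; 1.00: 38, 7; 2.50: 35, 17; 5.00: 32, 23; 12.0: 34, 21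

(readings scatter by 2 percentage points)

- what may be going on: starting complex <-> dormant form; complex with one exchanged + incoming ligand -> leaving ligand + complex with two exchanged; starting complex + incoming ligand -> leaving ligand + complex with one exchanged; complex with two exchanged + incoming ligand -> leaving ligand + complex with three exchanged

- time, not beyond 12 min, at which the flask holds most complex with one exchanged
- the amount of complex with one exchanged, in percent of the starting complex charged, at that time

Take that early ash reading as a first-exchange constant, counting the complex with one exchanged as the starting complex lost:

k = 4.65 /M/min

The quantity to carry is the exchange half-life, ln(2)/(k[incoming ligand]), the time in which the first exchange by itself, at [incoming ligand] as charged, halves starting complex (a pseudo-first-order half-life):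

ash run: 0.466 min
new flask: 0.355 min

The highest ash reading is 38% at 1.00 min, which is 2.15 exchange half-lives. It is a coarse reading with a scatter of 2 percentage points. Every exchange on the scheme takes incoming ligand, but the step to dormant form takes none, so counting the same number of half-lives in the new flask is an estimate:

stopping time = 2.15 × 0.355 min = 0.762 min

So charge the new flask as written and stop it near that time, not at 12 min, expecting about the ash peak reading.

The forecast gave 36% at 0.8 min, with a fall afterwards “once ligand is spent”. The new flask gives 37.8% at 0.725 min, and 28.6% at 12.0 min.

    starting complex ⇌ dormant form (K = 1.70, k = 0.0133 /s)
    complex with one exchanged + incoming ligand → leaving ligand + complex with two exchanged (k = 0.0515 /M/s)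
    starting complex + incoming ligand → leaving ligand + complex with one exchanged (k = 0.0859 /M/s)
    complex with two exchanged + incoming ligand → leaving ligand + complex with three exchanged (k = 0.190 /M/s)

At 0.274 min the new flask makes complex with one exchanged 2.71 times faster than it uses it, each step taken net, and the reckoned exchange half-life of 0.355 min is shorter than the 0.53 min half-life of complex with one exchanged by the second exchange by itself, the other concentrations as charged. Its peak stands 2.04 exchange half-lives in.

With 1.7 M of incoming ligand, the exchange half-life at that charge is 0.0877 min, so 12 min spans 137 of them if [incoming ligand] stayed as charged, and you expect hardly any starting complex at the end. That neighbour flask computes to 0.0084% of starting complex at 12.0 min, with 51% of its incoming ligand still there.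

The earlier runs and the new flask were generated by integration on assumed constants; the scatter is artificial.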